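Ring A is disconnected across C3–C4 (labdane numbering). Its quaternary C4, which bears the axial methyl and the equatorial oxygenated carbon C18 next to C5, is the retron of an epoxide-to-aldehyde ring contraction. In the precursor, a trans-fused bicyclo[5.4.0]undecene oxide, C18 is still a ring atom between C3 and C4. Lewis-acid opening at C4 and 1,2-shift of C3 turn the seven-membered ring into cyclohexane ring A, set C4 and extrude C18 as the aldehyde in one operation. The bicycle comes from (S)-carvone (ring B, C17, C4 and its methyl) by double alkylation at C10 and ring-closing metathesis; a hydroboration/alkyl–alkyl Suzuki coupling and an allylic reductive transposition complete ring B.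

Key step: step 5

Remark: labdane numbering is used for all intermediates (C17 = carbon on C8, C18 = oxygenated carbon on C4, C20 = methyl on C10); the target is read as the ent-labdane (4S,5S,9R,10S,13S).

Step 1
Reactants: 1 (S)-(+)-carvone
Product: 2 (5S,6R)-6-methylcarvone (trans epimer drawn; this centre is re-enolised in step 2)
Conditions: LiN(iPr)2, THF, −78 °C; MeI, −78 → 0 °C
Reagents that add atoms: iodomethane, CI
Why: kinetic deprotonation at the only α′-position (future C10) and C-methylation of the lithium enolate (enolate alkylation) should install C20.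

Step 2
Reactants: 2 (5S,6R)-6-methylcarvone; 3 5-iodopent-1-ene
Product: 4 (5R,6R)-2,6-dimethyl-6-(pent-4-en-1-yl)-5-(prop-1-en-2-yl)cyclohex-2-en-1-one
Conditions: LiN(iPr)2, THF, −78 → 0 °C; 3, HMPA, −78 °C → rt
Reagents that add atoms: 3 5-iodopent-1-ene, C=CCCCI
Why: enolate alkylation of the tetrasubstituted enolate should occur anti to the neighbouring C5 isopropenyl group, which puts the pentenyl arm trans and the methyl cis to isopropenyl and so fixes C10.

Step 3
Reactants: 4
Product: 5 trans-fused bicyclo[5.4.0]undecadienone (ring B enone C9=O/C7=C8; seven-membered ring C10–C1–C2–C3–C18=C4(CH3)–C5; H-5 anti to the C10 methyl)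
Conditions: second-generation Grubbs catalyst RuCl2(=CHPh)(H2IMes)(PCy3) (5 mol %), CH2Cl2, 40 °C
Reagents that add atoms: none
Why: ring-closing metathesis should join the pentenyl terminus to the isopropenyl group (the electron-poor enone alkene is inert) and close the trans-fused trisubstituted cycloheptene from two equatorial arms on neighbouring carbons.

Step 4
Reactants: 5
Product: 6 C4–C18 epoxide of 5, oxygen on the convex face (syn to H-5, anti to the C10 methyl)
Conditions: mCPBA, CH2Cl2, 0 °C
Reagents that add atoms: mCPBA, O=C(OO)c1cccc(Cl)c1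
Why: Prilezhaev epoxidation should select the electron-rich trisubstituted alkene over the enone and attack the convex face, because the axial C10 methyl sits under the concave face of the cycloheptene.

Step 5
Reactants: 6
Product: 7 keto aldehyde: trans-decalin enone in which C4 carries an axial methyl and an equatorial CHO (C18)
Conditions: MeAl(OAr)2 (MABR, Ar = 4-bromo-2,6-di-tert-butylphenyl, 20 mol %), CH2Cl2, −78 → −40 °C
Reagents that add atoms: none
Why: The aluminium Lewis acid binds the epoxide oxygen, the C4–O bond at the tertiary centre ionises, and the C18–C3 bond, held by the ring on the concave side antiperiplanar to the breaking C–O bond, shifts to C4 while C18 becomes the aldehyde carbon. This is a Meinwald epoxide–carbonyl rearrangement, the reaction type of α-pinene oxide to campholenic aldehyde and of trisubstituted epoxides under bulky aluminium phenoxides. Ring A is not closed by a cyclisation but by a suprafacial 1,2-alkyl shift that contracts the seven-membered ring (C3–C4 formed, C3–C18 broken). C4 is the only new stereocentre: C3 enters anti to the departing oxygen, with inversion at C4, so the convex-face epoxide should give the axial methyl (cis to the C10 methyl) and the equatorial CHO. The step needs opening at C4 and not at C18, which the tertiary centre secures, and migration of C3 and not hydride shift to a cycloheptanone, which the bulky phenoxide ligands and the ring geometry should favour.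

Step 6
Reactants: 7
Product: 8 hydroxy enone (C18–OH)
Conditions: NaBH4, MeOH/CH2Cl2, −78 °C
Reagents that add atoms: none
Why: borohydride reduction should take the aldehyde far faster than the conjugated C9 ketone, which is flanked by quaternary C10.

Step 7
Reactants: 8
Product: 9 diene alcohol (C9=C11H2 exocyclic, conjugated to C7=C8)
Conditions: Ph3PCH3Br, KOtBu (3 equiv each), toluene, 80 °C
Reagents that add atoms: methylenetriphenylphosphorane (from Ph3PCH3Br/KOtBu), C=P(c1ccccc1)(c1ccccc1)c1ccccc1
Why: Wittig methylenation by the small unstabilised ylide should add 1,2 to the hindered enone carbonyl and install C11, while the hydroxyl is carried as an inert alkoxide.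

Step 8
Reactants: 10 (E)-p-coumaric acid
Product: 12 (E)-4-(triisopropylsilyloxy)cinnamic acid, via bis-silylated coumarate 11 (not isolated)
Conditions: iPr3SiCl (2.2 equiv), imidazole, DMF, rt; then AcOH/THF/H2O, rt
Reagents that add atoms: chlorotri(isopropyl)silane, CC(C)[Si](Cl)(C(C)C)C(C)C
Why: silylation of phenol and acid followed by selective hydrolysis of the labile silyl ester should leave the base-stable aryl silyl ether (protecting-group chemistry).

Step 9
Reactants: 9; 12
Product: 13 diene ester (C18–O–CO–CH=CH–C6H4–OSi(iPr)3)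
Conditions: DCC, DMAP (cat.), CH2Cl2, 0 °C → rt
Reagents that add atoms: 12 (E)-4-(triisopropylsilyloxy)cinnamic acid, OC(=O)/C=C/c1ccc(O[Si](C(C)C)(C(C)C)C(C)C)cc1
Why: Steglich esterification should acylate the only hydroxyl, the equatorial primary C18–OH.

Step 10
Reactants: 14 (R)-4-methyldihydrofuran-2(3H)-one
Product: 15 (R)-4-bromo-3-methylbutanoic acid
Conditions: HBr (33 % in AcOH), 60 °C
Reagents that add atoms: hydrogen bromide, Br
Why: acid-promoted lactone opening by bromide at the primary C–O carbon (SN2) should not touch the stereocentre, the future C13.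

Step 11
Reactants: 15
Product: 16 2-(trimethylsilyl)ethyl (R)-4-bromo-3-methylbutanoate
Conditions: Me3SiCH2CH2OH, DCC, DMAP (cat.), CH2Cl2, 0 °C → rt
Reagents that add atoms: 2-(trimethylsilyl)ethanol, C[Si](C)(C)CCO
Why: Steglich esterification should give the fluoride-labile ester that masks C15.

Step 12
Reactants: 13; 16
Product: 18 labd-7-ene diester (C9–H set, full C11–C16 chain), via B-alkyl-9-BBN adduct 17 (not isolated)
Conditions: 9-BBN, THF, 0 °C → rt; then 16, Pd(OAc)2 (5 mol %), PCy3 (10 mol %), K3PO4·H2O, THF, rt → 40 °C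
Reagents that add atoms: 16 2-(trimethylsilyl)ethyl (R)-4-bromo-3-methylbutanoate, BrC[C@H](C)CC(=O)OCC[Si](C)(C)C
Why: anti-Markovnikov hydroboration of the exocyclic alkene from the face opposite the axial C10 methyl should deliver H-9 anti to that methyl (equatorial chain), and the B-alkyl Suzuki–Miyaura C(sp3)–C(sp3) coupling should then form C11–C12.

Step 13
Reactants: 18
Product: 19 allylic alcohol (C17–OH, C7=C8 retained)
Conditions: SeO2 (0.5 equiv), t-BuOOH, salicylic acid (cat.), CH2Cl2, rt
Reagents that add atoms: selenium dioxide, O=[Se]=O; tert-butyl hydroperoxide, CC(C)(C)OO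
Why: the ene/[2,3]-sigmatropic sequence of SeO2 allylic oxidation should functionalise the methyl on the more substituted alkene carbon (C17), as in the oxidation of drim-7-enes.

Step 14
Reactants: 19
Product: 22 silyl-protected target (C8=C17H2), via allylic sulfonylhydrazine 20 (not isolated), via allylic diazene 21 (not isolated)
Conditions: 2-O2NC6H4SO2NHNH2, PPh3, DEAD, N-methylmorpholine/THF, −30 °C → rt
Reagents that add atoms: none
Why: Mitsunobu displacement at the primary allylic C17, loss of sulfinic acid and retro-ene loss of N2 from the monoalkyl diazene (reductive allylic transposition) should deliver H to C7 and move the alkene to the exocyclic C8=C17 position.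

Step 15
Reactants: 22
Product: 23 target, (4S,5S,9R,10S,13S)-18-[(E)-4-hydroxycinnamoyloxy]labd-8(17)-en-15-oic acid
Conditions: Bu4NF (3 equiv), THF, 0 °C → rt; AcOH quench
Reagents that add atoms: none
Why: fluoride should cleave the aryl silyl ether and fragment the 2-(trimethylsilyl)ethyl ester (β-elimination) without attacking the hindered coumarate ester.

Compound list
1 | (S)-(+)-carvone | CC1=CC[C@H](C(C)=C)CC1=O | starting material
2 | (5S,6R)-6-methylcarvone | CC1=CC[C@H](C(C)=C)[C@@H](C)C1=O | intermediate
3 | 5-iodopent-1-ene | C=CCCCI | starting material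
4 | (5R,6R)-2,6-dimethyl-6-(pent-4-en-1-yl)-5-(prop-1-en-2-yl)cyclohex-2-en-1-one | CC1=CC[C@H](C(C)=C)[C@@](C)(CCCC=C)C1=O | intermediate
5 | trans-fused bicyclo[5.4.0]undecadienone (cycloheptene C18=C4) | CC1=CC[C@@H]2C(C)=CCCC[C@@]2(C)C1=O | intermediate
6 | convex-face C4–C18 epoxide of 5 | CC1=CC[C@@H]2[C@@]3(C)O[C@H]3CCC[C@@]2(C)C1=O | intermediate
7 | keto aldehyde (C4: axial CH3, equatorial CHO) | CC1=CC[C@@H]2[C@@](C)(C=O)CCC[C@@]2(C)C1=O | intermediate
8 | hydroxy enone (C18–OH) | CC1=CC[C@@H]2[C@@](C)(CO)CCC[C@@]2(C)C1=O | intermediate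
9 | diene alcohol (C9=C11H2) | CC1=CC[C@@H]2[C@@](C)(CO)CCC[C@@]2(C)C1=C | intermediate
10 | (E)-p-coumaric acid | OC(=O)/C=C/c1ccc(O)cc1 | starting material
11 | triisopropylsilyl (E)-4-(triisopropylsilyloxy)cinnamate | CC(C)[Si](C(C)C)(C(C)C)OC(=O)/C=C/c1ccc(O[Si](C(C)C)(C(C)C)C(C)C)cc1 | intermediate (not isolated)
12 | (E)-4-(triisopropylsilyloxy)cinnamic acid | OC(=O)/C=C/c1ccc(O[Si](C(C)C)(C(C)C)C(C)C)cc1 | intermediate
13 | diene ester | CC1=CC[C@@H]2[C@@](C)(COC(=O)/C=C/c3ccc(O[Si](C(C)C)(C(C)C)C(C)C)cc3)CCC[C@@]2(C)C1=C | intermediate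
14 | (R)-4-methyldihydrofuran-2(3H)-one | C[C@H]1COC(=O)C1 | starting material
15 | (R)-4-bromo-3-methylbutanoic acid | BrC[C@H](C)CC(=O)O | intermediate
16 | 2-(trimethylsilyl)ethyl (R)-4-bromo-3-methylbutanoate | BrC[C@H](C)CC(=O)OCC[Si](C)(C)C | intermediate
17 | B-alkyl-9-BBN adduct (boron on C11) | CC1=CC[C@@H]2[C@@](C)(COC(=O)/C=C/c3ccc(O[Si](C(C)C)(C(C)C)C(C)C)cc3)CCC[C@@]2(C)[C@@H]1CB1C2CCCC1CCC2 | intermediate (not isolated)
18 | labd-7-ene diester | CC1=CC[C@@H]2[C@@](C)(COC(=O)/C=C/c3ccc(O[Si](C(C)C)(C(C)C)C(C)C)cc3)CCC[C@@]2(C)[C@@H]1CC[C@H](C)CC(=O)OCC[Si](C)(C)C | intermediate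
19 | 17-hydroxy-labd-7-ene diester | OCC1=CC[C@@H]2[C@@](C)(COC(=O)/C=C/c3ccc(O[Si](C(C)C)(C(C)C)C(C)C)cc3)CCC[C@@]2(C)[C@@H]1CC[C@H](C)CC(=O)OCC[Si](C)(C)C | intermediate
20 | N-(C17-allyl)-N-(2-nitrobenzenesulfonyl)hydrazine | NN(CC1=CC[C@@H]2[C@@](C)(COC(=O)/C=C/c3ccc(O[Si](C(C)C)(C(C)C)C(C)C)cc3)CCC[C@@]2(C)[C@@H]1CC[C@H](C)CC(=O)OCC[Si](C)(C)C)S(=O)(=O)c1ccccc1[N+](=O)[O-] | intermediate (not isolated)
21 | C17 allylic diazene | N=NCC1=CC[C@@H]2[C@@](C)(COC(=O)/C=C/c3ccc(O[Si](C(C)C)(C(C)C)C(C)C)cc3)CCC[C@@]2(C)[C@@H]1CC[C@H](C)CC(=O)OCC[Si](C)(C)C | intermediate (not isolated)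
22 | silyl-protected target | C=C1CC[C@@H]2[C@@](C)(COC(=O)/C=C/c3ccc(O[Si](C(C)C)(C(C)C)C(C)C)cc3)CCC[C@@]2(C)[C@@H]1CC[C@H](C)CC(=O)OCC[Si](C)(C)C | intermediate
23 | (4S,5S,9R,10S,13S)-18-[(E)-4-hydroxycinnamoyloxy]labd-8(17)-en-15-oic acid | C=C1CC[C@@H]2[C@@](C)(COC(=O)/C=C/c3ccc(O)cc3)CCC[C@@]2(C)[C@@H]1CC[C@H](C)CC(=O)O | target

Total step count: 15. Longest linear sequence: 12 steps (steps 1–7, 9, 12–15, from (S)-carvone).

Steps most likely to fail

1. Step 5. After ionisation at C4, hydride shift from C18 may overtake migration of C3, so that the seven-membered ring is kept as a ketone, or the Lewis acid may be sequestered by the enone and the product aldehyde so that the reaction stalls. The fallback sets out from 5 and comes back at 7; it is a stepwise semipinacol contraction in which hydride shift is excluded by geometry. NBS in aqueous THF should convert 5 into the trans-bromohydrin F1 (bromine on C18 from the convex face, hydroxyl on C4). K2CO3 in MeOH should close it to the concave-face epoxide F2. MgBr2·OEt2 should open F2 at the tertiary carbon to the regioisomeric trans-bromohydrin F3, formed as its magnesium alkoxide with bromine on C4 on the convex face, in which only the C18–C3 ring bond can stand antiperiplanar to the C–Br bond. Warming should then give 7 by a Tiffeneau-type shift; the two inversions at C4 (bromide in, C3 in) lead to the same C4 configuration as the direct route.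

2. Step 12. Oxidative addition of the β-branched bromide 16 to the palladium–phosphine catalyst may be slow, so that β-hydride elimination and protodeboronation of the hindered borane 17 win. The fallback sets out from 13 and comes back at 18; it exchanges the roles of the partners and the mechanism. Hydroboration of 13 with 9-BBN and oxidation with NaBO3 should give the primary C11 alcohol F4, and I2/PPh3/imidazole the iodide F5. Zinc insertion (Zn, LiCl, THF) into 16 should give the alkylzinc bromide F6. A nickel-catalysed Negishi coupling (NiCl2·glyme, s-Bu-Pybox, DMA, rt), whose radical-type activation of the C11–I bond is insensitive to β-branching, should join F5 and F6 to 18.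

3. Step 2. C-alkylation of the hindered tetrasubstituted enolate by an unactivated primary iodide may be sluggish, so that proton transfer, O-alkylation or loss of HI from 3 take over. The fallback sets out from 2 and comes back at 4. The same enolate is alkylated by allyl bromide, a far better electrophile under the same facial control, to the allyl ketone F7. The monosubstituted allyl terminus is hydroborated selectively by 9-BBN to the borane F8, which is coupled in the same flask with vinyl bromide (Pd(dppf)Cl2, K3PO4, THF/DMF/H2O) to give 4.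

Further compounds
F1 | step 5 | trans-bromohydrin of 5 (Br on C18, OH on C4) | CC1=CC[C@@H]2[C@](C)(O)[C@@H](Br)CCC[C@@]2(C)C1=O
F2 | step 5 | concave-face C4–C18 epoxide (diastereomer of 6) | CC1=CC[C@@H]2[C@]3(C)O[C@@H]3CCC[C@@]2(C)C1=O
F3 | step 5 | regioisomeric trans-bromohydrin (Br on C4, OH on C18) | CC1=CC[C@@H]2[C@@](C)(Br)[C@H](O)CCC[C@@]2(C)C1=O
F4 | step 12 | C11 primary alcohol of the labd-7-ene coumarate | CC1=CC[C@@H]2[C@@](C)(COC(=O)/C=C/c3ccc(O[Si](C(C)C)(C(C)C)C(C)C)cc3)CCC[C@@]2(C)[C@@H]1CO
F5 | step 12 | C11 primary iodide | CC1=CC[C@@H]2[C@@](C)(COC(=O)/C=C/c3ccc(O[Si](C(C)C)(C(C)C)C(C)C)cc3)CCC[C@@]2(C)[C@@H]1CI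
F6 | step 12 | alkylzinc bromide from 16 | Br[Zn]C[C@H](C)CC(=O)OCC[Si](C)(C)C
F7 | step 2 | (5R,6R)-6-allyl-6-methylcarvone | CC1=CC[C@H](C(C)=C)[C@@](C)(CC=C)C1=O
F8 | step 2 | B-alkyl-9-BBN adduct of F7 | CC1=CC[C@H](C(C)=C)[C@@](C)(CCCB2C3CCCC2CCC3)C1=O
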